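- winter: solid substrate 0.50 M; partner 1.3 M; run made earlier
- flask: solid substrate 1.0 M; partner 1.30 M; time 8.0 min

- winter (time / s: product / %, solid substrate / %): 10.0: 3, 85; 15.0: 9, 84; 25.0: 16, 65; 30.0: 16, 64; 40.0: 28, 56; 50.0: 36, 44

(readings scatter by 2 percentage points)

- as a solid, counted per litre of solution: solid substrate
- candidate steps: solid substrate <-> dissolved substrate; dissolved substrate + partner -> product; partner -> decomposed reagent
- at the start none of the solid substrate is in solution

- Sunday's: doubling the dissolution coefficient of the solid substrate, all else as stated
- Friday's: doubling the amount of partner, all else as stated
- Saturday's: doubling the solubility of the solid substrate, all else as stated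

1. amount of product at 8.0 min, in percent of the solid substrate charged
2. the change that raises the amount of product at 8.0 min, in percent of the solid substrate charged most ("none" if none brings more than 2 percentage points) (Sunday's / Friday's / Saturday's / none)
3. amount of product at 8.0 min, in percent of the solid substrate charged, after Saturday's

1. The ratio that separates the charges of this flask and the winter run is partner to solid substrate: 1.30 here, less than the 2.60 of the winter run, with twice the solid substrate over the same partner.

2. The winter run reads 36% product at 50.0 s, with 44% still solid. I assume a solution standing over solid makes product at the same molar rate however much solid lies there, so this flask gains fractions of its charge half as fast.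

3. That gives 4.63 min, the clearing time: the flask's charge divided by the winter mean rate of product formation. The reading carries about 5.56% of scatter.

4. Now I check the mean. If partner falls straight and the rate follows it, its mean fraction is 61.5% here and 93.1% in the winter run, which stretches my estimate of the clearing time to 7.00 min, shorter than 8.0 min. No reading shows partner, so this assumes its decomposition stays slow.

5. I commit to a charge cleared before 8.0 min, with little for any change to add. The forecast says 96% (82% to 99.5%), none as best change and 99% after Saturday's, and of partner decomposition: “so I shade down slightly”.

6. The flask gives 52.5%; Friday's is best, gaining 33 percentage points; Saturday's gives 70.3%.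

    solid substrate ⇌ dissolved substrate, rate k1*(cs1 - [dissolved substrate]) while solid is left; crystals form when [dissolved substrate] > cs1 (solubility = 0.350 M, k = 0.0212 s⁻¹)
    dissolved substrate + partner → product (k = 0.0518 L mol⁻¹ s⁻¹)
    partner → decomposed reagent (k = 0.00870 s⁻¹)

The clearing time of 4.63 min is longer than the 1.3 min half-life of partner by decomposition alone, and this flask holds 1.20% of its partner, the limiting reagent, with 51.5% product at 4.00 min. The neighbour flask with 0.25 M of solid substrate has a clearing time of 1.16 min, shorter than that half-life, and it holds 99.2% product at 8.00 min.

All runs were generated by integration with constants of no real substance; the scatter is artificial.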